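Numbering used in the text: pyrrole N1, C2–C5. Quinoline positions carry one prime (N1′ to C8a′). Azecane positions carry two primes (N1″, C2″ to C10″).

## Analysis of the target

The target 22 has three ring systems. A central pyrrole carries identical 6,7-dihydroxyquinolin-5-yl groups on C3 and C4, and a trimethylene chain on N1 links it to a ten-membered azecane.

The only stereocentre is C3″ (S). It is a methyl-bearing carbon β to N1″ with no heteroatom on it and no second centre to relate to. It must therefore be set absolutely, by a C–C bond formation or from the chiral pool, and it cannot be corrected later.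

The route is built on the following feature. The core has a local twofold axis through N1 and the midpoint of C3–C4. Each half, N1–C2H=C3(Ar), is the enamine of one and the same (quinolin-5-yl)acetaldehyde, and the C3–C4 bond joins the two enamine β-carbons.

A second feature lies on each quinoline. The C5′–C(pyrrole) bond stands ortho to the C6′ oxygen, and C7′ is oxygenated too. Electrophilic substitution of a 6,7-dioxygenated quinoline cannot tell C5′ from C8′, but the C6′–O/C5′–C pair is the retron of an aromatic Claisen rearrangement.

A third feature is the segment N1″–C2″–C3″(CH3)–C4″. It is what is left of an α-methyl lactam, and ten ring members are six plus four.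

The sensitive groups are:
- the two catechols (air oxidation to o-quinones, chelation),
- the pyrrole with free C2–H and C5–H (acid, oxidants),
- three basic nitrogens that bind metals.

The difficulties are the crowding at C3/C4 (each C5′ is flanked by C6′–O and the peri C4′–H), the medium ring with its transannular strain, and the isolated stereocentre.

## Retrosynthetic reasoning

**22 ⇒ 21.** The four O–H groups are traced back to four O–CH3 groups. The catechols would not survive the oxidant of the key step or the handling in between, so they are unmasked last. Methyl is chosen because one methyl ether per quinoline is already present in 1. These ethers also tolerate 185 °C, periodate and silver. The forward step has to cleave four aryl methyl ethers without harming the pyrrole.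

**21 ⇒ two molecules of 9 plus 18.** Three pyrrole bonds are cut at once: C3–C4, N1–C2 and N1–C5.
- Cutting only the biaryl bonds would leave two crowded couplings on neighbouring positions.
- Cutting only N1–CH2 would leave the whole core unsolved.
- The chosen cut uses the local twofold axis. Both carbon halves are the same aldehyde 9, and the nitrogen arrives with its complete side chain in 18.
- No N-protecting group, no N-alkylation and no aryl halide or boronate is then needed.
- The forward reaction has to couple two enamine β-carbons oxidatively and close the ring by condensation.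
- The crowded C–C bond is made between sp3-type centres, before the ring is flattened, and the stereocentres that appear on the way are erased.

**9 ⇒ 7 ⇒ 6 ⇒ 4.** The aldehyde carbon of 9 comes from the internal alkene carbon of the allyl group of 7. The C5′–CH2 bond is cut and replaced by a C6′–O–allyl bond in 4. This is the only cut that makes the C6′ oxygen itself deliver the carbon to C5′, so the 5,6,7-pattern follows from the mechanism and not from a selectivity. The forward [3,3] shift has only C5′ to go to, since C7′ is blocked. The phenol 6 that it sets free is capped as the second methyl ether in 7.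

**4 ⇒ 3 ⇒ 1.** The pyridine ring of 3 is cut at N1′–C2′ and C4′–C4a′, which leads to the catalogue aminophenol 1 and a three-carbon unit. The free hydroxyl group of 1 becomes C6′–OH, and the methoxy group directs ring closure to its para position.

**18 ⇒ 17 ⇒ 16.** The primary amine and C2″H2 are both taken back one oxidation stage, to the nitrile and lactam of 17, so that a single reduction makes both. The N1″–CH2 bond of 17 is cut to the NH-lactam 16 and a three-carbon Michael acceptor.

**16 ⇒ 15 ⇒ 13.** After an alkene is reinstated at C5″=C6″ (15), the C3″–C4″ bond is cut and N1″–C6″ is re-formed. The ten-membered lactam collapses to the six-membered N-acyl-2-vinylpiperidine 13. A medium ring no longer has to be closed end to end, and C3″ is set in the same step by transfer of chirality from the piperidine C2. The forward [3,3] shift needs a defined enolate geometry and a chair transition state.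

**13 ⇒ 11 ⇒ 10.** The acyl group is exchanged for the carbamate of 11, and the vinyl group is cut at its C=C bond. This leads to the enantiopure catalogue aldehyde 10.

## Alternatives that were turned down

**Alternative 1:** the textbook route cuts the two biaryl bonds C3–C5′ and C4–C5′ and the N1–CH2 bond.
- Forward: 5-bromo-6,7-dimethoxyquinoline A1 is coupled twice, by Suzuki–Miyaura reaction, with 1-(triisopropylsilyl)pyrrole-3,4-bis(pinacol boronate) A2. Desilylation gives 3,4-bis(6,7-dimethoxyquinolin-5-yl)-1H-pyrrole A3. N-alkylation with (S)-1-(3-chloropropyl)-3-methylazecane A4 then gives 21.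
- Each coupling makes a biaryl bond flanked by C6′–OMe and the peri C4′–H, and the second one also stands next to the first quinoline.
- Electron-rich pyrrolyl boronates lose boron by protonolysis while a slow coupling waits.
- The bulky silyl group is needed only to steer functionalisation to C3/C4 and must be put on and taken off.
- A1 still needs a C5′-selective functionalisation.
- A4 is a γ-chloroamine that quaternises itself to an azetidinium salt.
- The symmetry of the core is not used, and the sequence is longer and more linear.

**Alternative 2:** this route cuts the same two C–C5′ bonds but traces both back to C6′–O bonds of one four-carbon tether.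
- Forward: a twofold aromatic Claisen rearrangement of 1,4-bis[(7-methoxyquinolin-6-yl)oxy]but-2-yne A5, one step from 3, gives 2,3-bis(6-hydroxy-7-methoxyquinolin-5-yl)buta-1,3-diene A6. Its four chain carbons would become C2–C5 after photooxygenation and condensation with 18.
- The idea uses the C6′–O/C5′–C retron twice and is very short.
- After the first [3,3] shift, however, the o-allenylphenol has a faster exit than the second shift. A [1,5]-hydrogen shift and an oxa-6π electrocyclisation lead to the pyrano[3,2-f]quinoline A7.
- From A7 the second shift can only end in a ring-closed skeleton with a C-methyl group, at the wrong oxidation level.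
- At the same temperature A6 would isomerise in the same way.
- What follows needs a four-electron oxidation of a crowded diene, which must reach the s-cis form, next to free phenols.
- The risk would sit in three places.

**Alternative 3:** this route cuts the pyrrole back to an alkyne.
- Forward: 1,2-bis(6,7-dimethoxyquinolin-5-yl)ethyne A8 undergoes an inverse-electron-demand Diels–Alder reaction with an electron-poor tetrazine diester to give dimethyl 4,5-bis(6,7-dimethoxyquinolin-5-yl)pyridazine-3,6-dicarboxylate A9. Reductive ring contraction then gives dimethyl 3,4-bis(6,7-dimethoxyquinolin-5-yl)-1H-pyrrole-2,5-dicarboxylate A10.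
- The triple bond of A8 is shielded by two methoxy groups and two peri C–H bonds, and it is not activated.
- A8 itself costs a C5′ halide and two alkynylations.
- A10 carries two ester groups that the target lacks. They would have to be hydrolysed and removed by a twofold decarboxylation.
- N1 would still need a separate alkylation.
- The step count would be roughly doubled.

Key step: step 12

Assumption: rotation about the two pyrrole–quinoline bonds is taken to be fast at room temperature, as the SMILES string shows no axial stereochemistry, so that C3″ is the only stereogenic element to control.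

## Route

Step 1
Reactants: 1 4-amino-2-methoxyphenol
Product: 3 7-methoxyquinolin-6-ol, via 7-methoxy-1,2-dihydroquinolin-6-ol 2 (not isolated)
Conditions: glycerol, 3-nitrobenzenesulfonic acid, FeSO4 (cat.), aq. H2SO4 (70%), 135 °C
Reagents that add atoms: glycerol, OCC(O)CO
Why: Skraup quinoline synthesis: the enal formed in the flask adds to the aniline nitrogen, the ring closes at the aniline carbon para to the methoxy group (the other ortho carbon is wedged between N and OMe), and 2 is dehydrogenated by the nitroarene. 4-Aminophenols and methoxyanilines are standard substrates of this reaction.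

Step 2
Reactants: 3 7-methoxyquinolin-6-ol
Product: 4 6-(allyloxy)-7-methoxyquinoline
Conditions: allyl bromide, K2CO3, DMF, rt
Reagents that add atoms: allyl bromide, C=CCBr
Why: Williamson ether synthesis; the phenoxide is far more nucleophilic than the quinoline nitrogen, so O-alkylation should win with about one equivalent of the halide.

Step 3
Reactants: 4 6-(allyloxy)-7-methoxyquinoline
Product: 6 5-allyl-7-methoxyquinolin-6-ol, via 5-allyl-7-methoxyquinolin-6(5H)-one 5 (not isolated)
Conditions: 1,2-dichlorobenzene, 185 °C, argon
Reagents that add atoms: none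
Why: Aromatic Claisen rearrangement, a [3,3] shift that carries the allyl group from the C6′ oxygen to C5′. C7′ is blocked by the methoxy group and the C5′–C6′ bond has the high double-bond character known from 2-naphthyl ethers, so only dienone 5 can tautomerise to a phenol.

Step 4
Reactants: 6 5-allyl-7-methoxyquinolin-6-ol
Product: 7 5-allyl-6,7-dimethoxyquinoline
Conditions: MeI (1.1 equiv), K2CO3, acetone, rt
Reagents that add atoms: iodomethane, CI
Why: Williamson O-methylation. The cap is needed because a free ortho-hydroxyl group would trap the aldehyde of step 5 as a lactol and then a benzofuran-type ring.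

Step 5
Reactants: 7 5-allyl-6,7-dimethoxyquinoline
Product: 9 2-(6,7-dimethoxyquinolin-5-yl)acetaldehyde, via 3-(6,7-dimethoxyquinolin-5-yl)propane-1,2-diol 8 (not isolated)
Conditions: OsO4 (cat.), NaIO4, 2,6-lutidine, dioxane/H2O, rt
Reagents that add atoms: OsO4, O=[Os](=O)(=O)=O (delivers the oxygen atoms of 8); NaIO4, [Na+].[O-]I(=O)(=O)=O (reoxidant and terminal source of that oxygen)
Why: Lemieux–Johnson cleavage: dihydroxylation of the only alkene and glycol cleavage in one flask. It avoids ozone, which could attack the electron-rich benzo ring, and lutidine suppresses over-oxidation; 9 is used without storage.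

Step 6
Reactants: 10 tert-butyl (S)-2-formylpiperidine-1-carboxylate
Product: 11 tert-butyl (S)-2-vinylpiperidine-1-carboxylate
Conditions: Ph3PCH3Br, KN(SiMe3)2, THF, −78 °C to rt
Reagents that add atoms: methyltriphenylphosphonium bromide, C[P+](c1ccccc1)(c1ccccc1)c1ccccc1.[Br-]
Why: Wittig methylenation; the unstabilised ylide adds to the aldehyde at low temperature faster than it enolises it, so the configuration at C2 should be kept.

Step 7
Reactants: 11 tert-butyl (S)-2-vinylpiperidine-1-carboxylate
Product: 13 (S)-1-(2-vinylpiperidin-1-yl)propan-1-one, via (S)-2-vinylpiperidine hydrochloride 12 (not isolated)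
Conditions: HCl (4 M in dioxane), rt; evaporation; EtCOCl, Et3N, CH2Cl2, 0 °C
Reagents that add atoms: propionyl chloride, CCC(=O)Cl; hydrogen chloride, Cl (chloride of 12 only)
Why: Acidolysis of the carbamate and N-acylation of the amine; the volatile amine is kept as its salt until it is acylated, and no bond at the stereocentre is touched.

Step 8
Reactants: 13 (S)-1-(2-vinylpiperidin-1-yl)propan-1-one
Product: 15 (3S,5E)-3-methyl-3,4,7,8,9,10-hexahydroazecin-2(1H)-one, via lithium (Z)-1-[(S)-2-vinylpiperidin-1-yl]prop-1-en-1-olate 14 (not isolated)
Conditions: LiN(SiMe3)2, toluene, reflux; then H2O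
Reagents that add atoms: LiN(SiMe3)2, [Li+].C[Si](C)(C)[N-][Si](C)(C)C (lithium of 14 only; nothing stays in 15)
Why: Amide-enolate aza-Claisen rearrangement with four-atom ring expansion, a reaction type known for 1-acyl-2-vinylpiperidines. The Z(O)-enolate 14 (methyl trans to nitrogen, which avoids allylic strain) reacts through a chair in which the methyl group and piperidine C3 are both equatorial, so the S configuration at piperidine C2 is relayed to S at C3″ while the E alkene forms. The shift is irreversible because a delocalised lactam anion results, and this anion also shields C3″–H from deprotonation.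

Step 9
Reactants: 15 (3S,5E)-3-methyl-3,4,7,8,9,10-hexahydroazecin-2(1H)-one
Product: 16 (S)-3-methylazecan-2-one
Conditions: H2 (1 atm), Pd/C, MeOH, rt
Reagents that add atoms: none
Why: Catalytic hydrogenation of a strained E alkene in a medium ring; the stereocentre is not allylic to a leaving group and is not affected.

Step 10
Reactants: 16 (S)-3-methylazecan-2-one
Product: 17 (S)-3-(3-methyl-2-oxoazecan-1-yl)propanenitrile
Conditions: acrylonitrile, KOC(CH3)3 (cat.), THF/t-BuOH, 0 °C to rt
Reagents that add atoms: acrylonitrile, C=CC#N
Why: Base-catalysed cyanoethylation (aza-Michael addition) of a lactam N–H, the reaction type used on simple lactams on a large scale. The N–H is many orders of magnitude more acidic than C3″–H, so a catalytic alkoxide should not epimerise the centre.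

Step 11
Reactants: 17 (S)-3-(3-methyl-2-oxoazecan-1-yl)propanenitrile
Product: 18 (S)-3-(3-methylazecan-1-yl)propan-1-amine
Conditions: BH3·THF, THF, reflux; then HCl, MeOH, reflux; NaOH
Reagents that add atoms: none
Why: Borane reduces the tertiary lactam and the nitrile in the same operation. As a non-basic hydride source it avoids the E1cB loss of the cyanoethyl group, and acidic methanolysis breaks the amine–borane complexes.

Step 12
Reactants: 9 2-(6,7-dimethoxyquinolin-5-yl)acetaldehyde (two equivalents); 18 (S)-3-(3-methylazecan-1-yl)propan-1-amine
Product: 21 3,4-bis(6,7-dimethoxyquinolin-5-yl)-1-{3-[(S)-3-methylazecan-1-yl]propyl}-1H-pyrrole, via N-alkyl imine of the aldehyde 19 (not isolated), via 2,3-diaryl-1,4-diimine 20 (not isolated)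
Conditions: 9 (2.2 equiv), 18 (1 equiv), AgOAc (4 equiv), NaOAc, THF, 60 °C, argon, dark
Reagents that add atoms: none
Why: Amine 18 condenses with 9 to imine 19, whose enamine tautomer is the most easily oxidised π system in the flask; AgOAc removes one electron, the radical cation is captured at its β-carbon by a second enamine and a second AgOAc completes the two-electron balance, so that the C3–C4 bond is made between the two benzylic carbons in diimine 20. One imine of 20 tautomerises to the enamine, its nitrogen adds to the other C=N carbon in a 5-exo-trig closure, and expulsion of one molecule of 18, which re-enters as 19, aromatises the ring as in the second half of a Paal–Knorr synthesis. The closest known reaction type is the AgOAc-mediated oxidative condensation of electron-rich arylacetaldehydes with primary alkylamines to 1-alkyl-3,4-diarylpyrroles. In one operation the bonds C3–C4, N1–C2 and N1–C5 and the last ring are formed and all three fragments are joined, from two precursors that are each about a third of the product. The two stereocentres of 20 arise without control as a dl/meso mixture, but both are erased on aromatisation, so the step is stereoconvergent, and the remote centre C3″ has no acidic or oxidisable neighbour and is not touched. Regiochemistry is fixed by the mechanism: only one aldehyde is present, and coupling through the enamine β-carbons can give only the 3,4-diaryl pattern with C2–H and C5–H free. The chemoselectivity needed is oxidation of the enamine in preference to the trialkylamine N1″, the dimethoxyquinolines and product 21; it is secured by the much lower oxidation potential of the enamine and by the twist of the quinolines in 21, while the excess of AgOAc allows for silver held by the basic nitrogens and NaOAc buffers the acid formed.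

Step 13
Reactants: 21 3,4-bis(6,7-dimethoxyquinolin-5-yl)-1-{3-[(S)-3-methylazecan-1-yl]propyl}-1H-pyrrole
Product: 22 target
Conditions: BBr3 (excess), CH2Cl2, −78 °C to rt; then H2O, NaHCO3 (degassed), argon
Reagents that add atoms: none
Why: Lewis-acid cleavage of aryl methyl ethers, the usual last step for polyphenolic 3,4-diarylpyrrole alkaloids. The three basic nitrogens are complexed first, which makes the pyrrole poorer in electrons and protects it from acid-induced oligomerisation; work-up under argon guards the catechols.

## Compound list

1 | 4-amino-2-methoxyphenol | COc1cc(N)ccc1O | starting material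
2 | 7-methoxy-1,2-dihydroquinolin-6-ol | COc1cc2c(cc1O)C=CCN2 | intermediate
3 | 7-methoxyquinolin-6-ol | COc1cc2ncccc2cc1O | intermediate
4 | 6-(allyloxy)-7-methoxyquinoline | COc1cc2ncccc2cc1OCC=C | intermediate
5 | 5-allyl-7-methoxyquinolin-6(5H)-one (racemic) | COC1=Cc2ncccc2C(CC=C)C1=O | intermediate
6 | 5-allyl-7-methoxyquinolin-6-ol | COc1cc2ncccc2c(CC=C)c1O | intermediate
7 | 5-allyl-6,7-dimethoxyquinoline | COc1cc2ncccc2c(CC=C)c1OC | intermediate
8 | 3-(6,7-dimethoxyquinolin-5-yl)propane-1,2-diol (racemic) | COc1cc2ncccc2c(CC(O)CO)c1OC | intermediate
9 | 2-(6,7-dimethoxyquinolin-5-yl)acetaldehyde | COc1cc2ncccc2c(CC=O)c1OC | intermediate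
10 | tert-butyl (S)-2-formylpiperidine-1-carboxylate | O=C[C@@H]1CCCCN1C(=O)OC(C)(C)C | starting material
11 | tert-butyl (S)-2-vinylpiperidine-1-carboxylate | C=C[C@@H]1CCCCN1C(=O)OC(C)(C)C | intermediate
12 | (S)-2-vinylpiperidine hydrochloride | C=C[C@@H]1CCCCN1.Cl | intermediate
13 | (S)-1-(2-vinylpiperidin-1-yl)propan-1-one | C=C[C@@H]1CCCCN1C(=O)CC | intermediate
14 | lithium (Z)-1-[(S)-2-vinylpiperidin-1-yl]prop-1-en-1-olate | C/C=C(\[O-])N1CCCC[C@H]1C=C.[Li+] | intermediate
15 | (3S,5E)-3-methyl-3,4,7,8,9,10-hexahydroazecin-2(1H)-one | C[C@H]1C/C=C/CCCCNC1=O | intermediate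
16 | (S)-3-methylazecan-2-one | C[C@H]1CCCCCCCNC1=O | intermediate
17 | (S)-3-(3-methyl-2-oxoazecan-1-yl)propanenitrile | C[C@H]1CCCCCCCN(CCC#N)C1=O | intermediate
18 | (S)-3-(3-methylazecan-1-yl)propan-1-amine | C[C@H]1CCCCCCCN(CCCN)C1 | intermediate
19 | (E)-2-(6,7-dimethoxyquinolin-5-yl)-N-{3-[(S)-3-methylazecan-1-yl]propyl}ethan-1-imine | C[C@H]1CCCCCCCN(CCC/N=C/Cc2c(OC)c(OC)cc3ncccc23)C1 | intermediate
20 | 2,3-bis(6,7-dimethoxyquinolin-5-yl)-N1,N4-bis{3-[(S)-3-methylazecan-1-yl]propyl}butane-1,4-diimine (dl/meso mixture at C2 and C3) | C[C@H]1CCCCCCCN(CCCN=CC(c2c(OC)c(OC)cc3ncccc23)C(C=NCCCN2CCCCCCC[C@H](C)C2)c2c(OC)c(OC)cc3ncccc23)C1 | intermediate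
21 | 3,4-bis(6,7-dimethoxyquinolin-5-yl)-1-{3-[(S)-3-methylazecan-1-yl]propyl}-1H-pyrrole | C[C@H]1CCCCCCCN(CCCn2cc(-c3c(OC)c(OC)cc4ncccc34)c(-c3c(OC)c(OC)cc4ncccc34)c2)C1 | intermediate
22 | target | C[C@H]1CCCCCCCN(CCCn2cc(-c3c(O)c(O)cc4ncccc34)c(-c3c(O)c(O)cc4ncccc34)c2)C1 | target

## Step count and least certain steps

- Total: 13 steps.
- Longest linear sequence: 8 steps (steps 6 to 13, from 10).
- The aldehyde branch (steps 1 to 5) joins at step 12.

**Step 12 (key step).** The C–C coupling joins two benzylic positions that each carry a quinoline with two flanking groups, so it may be slow. Several processes could then take over: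
- aldol-type self-condensation of the aldehyde,
- further oxidation of the enamine,
- oxidation at the tertiary amine,
- sequestering of silver by the three basic nitrogens.

The fallback gives up the ring construction and makes the two biaryl bonds on a preformed pyrrole. It sets out from 3 and 16 and comes back at 21. Bromination of 3 with N-bromosuccinimide (MeCN, 0 °C) should go ortho to the hydroxyl group at C5′ and give 5-bromo-7-methoxyquinolin-6-ol F1. O-methylation (MeI, K2CO3) gives 5-bromo-6,7-dimethoxyquinoline F2. Miyaura borylation (B2pin2, Pd(dppf)Cl2, KOAc, dioxane) gives 6,7-dimethoxy-5-(4,4,5,5-tetramethyl-1,3,2-dioxaborolan-2-yl)quinoline F3. F3 is then coupled twice, by Suzuki–Miyaura reaction (Pd(OAc)2/SPhos, K3PO4), with 3,4-dibromo-1-(triisopropylsilyl)pyrrole F4, which is made from 1-(triisopropylsilyl)pyrrole and two equivalents of N-bromosuccinimide. This gives 3,4-bis(6,7-dimethoxyquinolin-5-yl)-1-(triisopropylsilyl)pyrrole F5, and Bu4NF sets free 3,4-bis(6,7-dimethoxyquinolin-5-yl)-1H-pyrrole F6. In parallel, LiAlH4 reduces 16 to (S)-3-methylazecane F7, which 1-bromo-3-chloropropane and K2CO3 turn into (S)-1-(3-chloropropyl)-3-methylazecane F8. The sodium salt of F6 (NaH, DMF) is alkylated with freshly made F8 to give 21.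

**Step 8.** LiN(SiMe3)2 deprotonates the amide only to a small equilibrium share. At reflux, fragmentation of the enolate with loss of the acyl group may compete. Leakage through a boat transition state or through the minor enolate geometry would erode the enantiomeric purity, and this cannot be repaired later.

The fallback replaces the hot anionic shift by the charge-accelerated zwitterionic variant on a tertiary amine at room temperature, with the side chain already on nitrogen. It sets out from 12 and comes back at 17, so that steps 9 and 10 are merged into it. Salt 12 is set free with K2CO3 and added to acrylonitrile (MeOH, rt) to give (S)-3-(2-vinylpiperidin-1-yl)propanenitrile F9. Propionyl chloride, i-Pr2NEt and TiCl4(THF)2 in CH2Cl2 generate methylketene, which acylates the amine. The acylammonium Z-enolate rearranges through the same chair to (S,E)-3-(3-methyl-2-oxo-3,4,7,8,9,10-hexahydroazecin-1(2H)-yl)propanenitrile F10. Hydrogenation over Pd/C gives 17.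

**Step 1.** The electron-rich aminophenol may be oxidised to tar or sulfonated in the hot acid before the ring closes. A minor closure at the carbon between N and OMe is also possible.

The fallback builds the pyridine ring thermally, without strong acid or oxidant. It sets out from 1 and comes back at 3. Condensation of 1 with 5-(methoxymethylene)-2,2-dimethyl-1,3-dioxane-4,6-dione gives 5-{[(4-hydroxy-3-methoxyphenyl)amino]methylene}-2,2-dimethyl-1,3-dioxane-4,6-dione F11. Thermolysis in diphenyl ether at 250 °C closes the ring through the ketene to 6-hydroxy-7-methoxyquinolin-4(1H)-one F12. POCl3, followed by aqueous work-up, gives 4-chloro-7-methoxyquinolin-6-ol F13. Hydrogenolysis (H2, Pd/C, Et3N) gives 3.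

**Step 10.** Conjugate addition of the hindered medium-ring lactam anion may be sluggish and reversible, with anionic polymerisation of the acceptor as the competing process. Loss of the cyanoethyl group could also occur in step 11.

The fallback changes the nucleophile from a lactam to a secondary amine. It sets out from 16 and comes back at 18. LiAlH4 reduces 16 to (S)-3-methylazecane F7, the compound already met in the fallback to step 12. This adds to acrylonitrile in MeOH without a catalyst to give (S)-3-(3-methylazecan-1-yl)propanenitrile F14. LiAlH4 reduces F14 to 18, at the cost of one more step.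

**Step 13.** Three processes threaten this step: incomplete cleavage of the four ethers, acid-induced oligomerisation of the pyrrole, and air oxidation of the catechols during neutralisation.

The fallback moves the hard ether cleavage to an early, robust compound and ends with a mild acetal cleavage. It sets out from 6 and comes back at 22. AlCl3/pyridine (CH2Cl2, reflux), which is selective for a methyl ether next to a free phenol, gives 5-allylquinoline-6,7-diol F15. MOMCl and i-Pr2NEt give 5-allyl-6,7-bis(methoxymethoxy)quinoline F16. The conditions of step 5 give 2-[6,7-bis(methoxymethoxy)quinolin-5-yl]acetaldehyde F17. The conditions of step 12 with 18 give 3,4-bis[6,7-bis(methoxymethoxy)quinolin-5-yl]-1-{3-[(S)-3-methylazecan-1-yl]propyl}-1H-pyrrole F18. HCl in degassed MeOH at 40 °C gives 22.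

## Further compounds

F1 | step 12 | 5-bromo-7-methoxyquinolin-6-ol | COc1cc2ncccc2c(Br)c1O
F2 | step 12 | 5-bromo-6,7-dimethoxyquinoline | COc1cc2ncccc2c(Br)c1OC
F3 | step 12 | 6,7-dimethoxy-5-(4,4,5,5-tetramethyl-1,3,2-dioxaborolan-2-yl)quinoline | COc1cc2ncccc2c(B2OC(C)(C)C(C)(C)O2)c1OC
F4 | step 12 | 3,4-dibromo-1-(triisopropylsilyl)pyrrole | CC(C)[Si](C(C)C)(C(C)C)n1cc(Br)c(Br)c1
F5 | step 12 | 3,4-bis(6,7-dimethoxyquinolin-5-yl)-1-(triisopropylsilyl)pyrrole | COc1cc2ncccc2c(-c2cn([Si](C(C)C)(C(C)C)C(C)C)cc2-c2c(OC)c(OC)cc3ncccc23)c1OC
F6 | step 12 | 3,4-bis(6,7-dimethoxyquinolin-5-yl)-1H-pyrrole | COc1cc2ncccc2c(-c2c[nH]cc2-c2c(OC)c(OC)cc3ncccc23)c1OC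
F7 | step 12 | (S)-3-methylazecane | C[C@H]1CCCCCCCNC1
F8 | step 12 | (S)-1-(3-chloropropyl)-3-methylazecane | C[C@H]1CCCCCCCN(CCCCl)C1
F9 | step 8 | (S)-3-(2-vinylpiperidin-1-yl)propanenitrile | C=C[C@@H]1CCCCN1CCC#N
F10 | step 8 | (S,E)-3-(3-methyl-2-oxo-3,4,7,8,9,10-hexahydroazecin-1(2H)-yl)propanenitrile | C[C@H]1C/C=C/CCCCN(CCC#N)C1=O
F11 | step 1 | 5-{[(4-hydroxy-3-methoxyphenyl)amino]methylene}-2,2-dimethyl-1,3-dioxane-4,6-dione | COc1cc(NC=C2C(=O)OC(C)(C)OC2=O)ccc1O
F12 | step 1 | 6-hydroxy-7-methoxyquinolin-4(1H)-one | COc1cc2[nH]ccc(=O)c2cc1O
F13 | step 1 | 4-chloro-7-methoxyquinolin-6-ol | COc1cc2nccc(Cl)c2cc1O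
F14 | step 10 | (S)-3-(3-methylazecan-1-yl)propanenitrile | C[C@H]1CCCCCCCN(CCC#N)C1
F15 | step 13 | 5-allylquinoline-6,7-diol | C=CCc1c(O)c(O)cc2ncccc12
F16 | step 13 | 5-allyl-6,7-bis(methoxymethoxy)quinoline | C=CCc1c(OCOC)c(OCOC)cc2ncccc12
F17 | step 13 | 2-[6,7-bis(methoxymethoxy)quinolin-5-yl]acetaldehyde | O=CCc1c(OCOC)c(OCOC)cc2ncccc12
F18 | step 13 | 3,4-bis[6,7-bis(methoxymethoxy)quinolin-5-yl]-1-{3-[(S)-3-methylazecan-1-yl]propyl}-1H-pyrrole | C[C@H]1CCCCCCCN(CCCn2cc(-c3c(OCOC)c(OCOC)cc4ncccc34)c(-c3c(OCOC)c(OCOC)cc4ncccc34)c2)C1
A1 | alternative 1 | 5-bromo-6,7-dimethoxyquinoline | COc1cc2ncccc2c(Br)c1OC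
A2 | alternative 1 | 1-(triisopropylsilyl)-3,4-bis(4,4,5,5-tetramethyl-1,3,2-dioxaborolan-2-yl)pyrrole | CC(C)[Si](C(C)C)(C(C)C)n1cc(B2OC(C)(C)C(C)(C)O2)c(B2OC(C)(C)C(C)(C)O2)c1
A3 | alternative 1 | 3,4-bis(6,7-dimethoxyquinolin-5-yl)-1H-pyrrole | COc1cc2ncccc2c(-c2c[nH]cc2-c2c(OC)c(OC)cc3ncccc23)c1OC
A4 | alternative 1 | (S)-1-(3-chloropropyl)-3-methylazecane | C[C@H]1CCCCCCCN(CCCCl)C1
A5 | alternative 2 | 1,4-bis[(7-methoxyquinolin-6-yl)oxy]but-2-yne | COc1cc2ncccc2cc1OCC#CCOc1cc2cccnc2cc1OC
A6 | alternative 2 | 2,3-bis(6-hydroxy-7-methoxyquinolin-5-yl)buta-1,3-diene | C=C(c1c(O)c(OC)cc2ncccc12)C(=C)c1c(O)c(OC)cc2ncccc12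
A7 | alternative 2 | 5-methoxy-1-{[(7-methoxyquinolin-6-yl)oxy]methyl}-3H-pyrano[3,2-f]quinoline | COc1cc2ncccc2c2c1OCC=C2COc1cc2cccnc2cc1OC
A8 | alternative 3 | 1,2-bis(6,7-dimethoxyquinolin-5-yl)ethyne | COc1cc2ncccc2c(C#Cc2c(OC)c(OC)cc3ncccc23)c1OC
A9 | alternative 3 | dimethyl 4,5-bis(6,7-dimethoxyquinolin-5-yl)pyridazine-3,6-dicarboxylate | COC(=O)c1nnc(C(=O)OC)c(-c2c(OC)c(OC)cc3ncccc23)c1-c1c(OC)c(OC)cc2ncccc12
A10 | alternative 3 | dimethyl 3,4-bis(6,7-dimethoxyquinolin-5-yl)-1H-pyrrole-2,5-dicarboxylate | COC(=O)c1[nH]c(C(=O)OC)c(-c2c(OC)c(OC)cc3ncccc23)c1-c1c(OC)c(OC)cc2ncccc12
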